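(All runs are simulated with made-up constants; scatter was added.)

Start at the late end of the autumn run: from 1.25 d to 2.50 d target rises 4.29 times, close to the square of the time ratio of 2.00.

| flask | starting material | coupling partner | remark | time |
|---|---|---|---|---|
| autumn | 2 M | 1.1 equiv | run made earlier |  |
| blue | 2.0 M | 1.10 equiv | a single well-mixed tank run continuously and read at steady state, 4.0 d in it on average |  |
| red | 2.0 M | 1.10 equiv | a closed flask charged with all of it at once and left for 4.0 d | 4.0 d |
| ochre | 2.0 M | 1.10 equiv | a single well-mixed tank run continuously and read at steady state, 20.0 d in it on average |  |
| teal | 2.0 M | 1.10 equiv (fed, over 4.00 d) | a stirred flask in which coupling partner is dosed at a steady rate over 4.00 d without added volume, worked up at 4.0 d | 4.0 d |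

autumn run (percent of the starting material charged)

| time / d | target / % | starting material / % |
|---|---|---|
| 0.208 | 0 | 7.5 |
| 0.333 | 0 | 1.2 |
| 0.625 | 1.1 | 0 |
| 1.25 | 4.8 | 0.4 |
| 2.50 | 20.6 | 1.5 |

(standard deviation of a reading: 1 percentage point)

- the stated concentrations are those of everything mixed, before any reaction; amounts are the same in each set-up
- the feed brings no volume worth counting
- the earlier runs were made in a closed, stirred flask

1. the set-up with the highest amount of target at the outlet or at the end, in percent of the starting material put in ("none" if the first two lie within 2 percentage points) (blue / red / ochre / teal / none)
2. amount of target at the outlet or at the end, in percent of the starting material put in, blue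
3. amount of target at the outlet or at the end, in percent of the starting material put in, red
4. amount of target at the outlet or at the end, in percent of the starting material put in, ochre
5. amount of target at the outlet or at the end, in percent of the starting material put in, teal

Read that square as a lag (an induction period), and picture two equal slow steps in line. Call the mean time of each step the chain time τ, and let x be time divided by τ. Target's share of the charge is then one minus (one plus x) times e to the minus x, which a few trial values solve.

Reckon τ twice. The reading at 1.25 d gives 3.60 d. The reading at 2.50 d gives 2.99 d. They part, so ask which one cheats. Both carry a scatter of 1 percentage point, but the early reading is the smaller one, so it suffers more. Keep 2.99 d. Starting material's first-order time, 0.0803 d, is far shorter, so count that step as instant.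

Now use τ. For red, the closed flask, the curve gives 38.7 %. In a tank with mean residence T, each step passes T/(T+τ), and two steps square it. Blue, at 4.0 d, gives 32.7 %, and ochre, at 20.0 d, gives 75.7 %, so bet on ochre.

Teal is a wager, since no run varied coupling partner. Starting material's time between the first two autumn readings is 0.0682 d, no longer than the 0.0803 d above, so these readings show no slowing of its loss as it nears its end. Take teal equal to red.

The forecast also names ochre, but it parts from this reckoning at every set-up, higher with blue 48 %, red 47 % and ochre 85 %, and lower with teal 16 %, holding that "Dosing delays intermediate formation".

The flask gives blue 32.8 %, red 39.6 %, ochre 75.3 % and teal 39.6 %, so ochre is highest, and teal matches red.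

    starting material → intermediate A (k = 1.50 × 10⁻⁴ /s)
    intermediate A ⇌ intermediate B (K = 16.0, k = 3.30 × 10⁻⁵ /s)
    intermediate B ⇌ intermediate C (K = 1.40, k = 1.10 × 10⁻⁵ /s)
    intermediate B ⇌ intermediate D (K = 1.30, k = 3.60 × 10⁻⁶ /s)
    intermediate B → intermediate E (k = 1.90 × 10⁻⁵ /s)
    intermediate E → target (k = 1.00 × 10⁻⁵ /s)
    intermediate D ⇌ intermediate A (k = 1.50 × 10⁻⁵ /s)
    coupling partner → decomposition product (k = 4.80 × 10⁻⁹ /s)

Set the times side by side: intermediate E goes to target with a half-life of 0.80 d, longer than the 0.42 d of intermediate B going to intermediate E, each by that loss alone. Counted in τ, blue's 4.0 d on average is 1.34 chain times and its outlet holds 32.8 % target, while ochre's 20.0 d on average is 6.69 chain times and its outlet holds 75.3 %.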